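## The problem

Compound 32 joins two ring systems through the single bond C8–C14. The first is a cis-fused hydroazulene: cycloheptane C10–C1–C2–C3–C4–C5–C9 on cyclopentane C5–C6–C7–C8–C9, with an exocyclic methylene on C10 (C20), two methyl groups on C4 and a methyl group (C17) on quaternary C8. The second is a 2,7-dioxabicyclo[3.2.1]octan-3-one: C14 is the one-carbon bridge, C15 the acetal bridgehead, C13 the carbon bridgehead, C11 the lactone carbonyl, C12 the acetoxy carbon and C16 the ether carbon that bears the methyl ester.

There are eight stereocentres (C5, C8, C9 and C12–C16). Because C8–C14 links a quaternary to a tertiary centre with free rotation, neither ring system can pass its configuration to the other through a ring. Within the carbocycle, C8 can direct C5 and C9 if the seven-membered ring is delivered from a group on C8. Within the bicycle, C16 (an α-hydroxy ester centre that can be bought) can direct C13 and C14 through closure of the tetrahydrofuran, C15 follows from bridging, and C12 from the shape of the bicycle.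

The fragile groups are the acyloxy acetal at C15, the base-labile α-acetoxy lactone, the epimerisable C16 ester centre and the 1,1-disubstituted alkene. The alkene rules out hydrogenation, ozone and strong protic acid once it is in place, and it can capture a cation at C15. The bicycle must therefore be built last and under buffered conditions.

The feature that opens the carbocycle is this: C9–C10 and C5–C4 both lie on the face of C17, and C10 and C3 stand 1,4 to each other. C10–C1–C2–C3–C4 is then the carbon ring of 2-methylcyclopentane-1,3-dione after [2+2] addition to a C5=C9 alkene and retro-aldol cleavage, with C17 acting as a carboxyl tether.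

## Retrosynthesis

**32 to 29 (C12–O).** The acetate and the C12–O bond are removed first, via alcohol 31, because an α-acetoxy lactone would not survive earlier steps. Carrying the oxygen through the radical step would need a captodative acceptor and would leave C12 uncontrolled. Lactone 29 has one stereocentre fewer. The forward step needs enolisation of the lactone in preference to the C16 ester, and attack of the oxidant on the face away from the hydroazulene.

**29 to 27 (C15–O acyl).** The lactone bond to the acetal carbon is cut, giving monocyclic tetrahydrofuran 27 with a methyl acetal at C15 and a tert-butyl ester at C11. This is preferred to oxidising a bis-acetal, which would need C11 at the aldehyde level and a late oxidation next to the alkene. The forward step must ionise C15 without protonating the C10 methylene; C15 needs no control because it can only bridge on one face.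

**27 to 22 + 25 (C14–C13).** The bond is cut as a 5-exo radical cyclisation of bromoacetal 26, assembled from enol ether 22, alcohol 25 and a bromonium source. Intermolecular additions of a C14 enolate equivalent were set aside because nothing would control C14 next to the freely rotating C8. Here C16 of 25 sets C13 and C14 inside a five-membered transition state, and the configurations at C14 and C15 of 26 do not matter. Alcohol 25 comes in one step from hydroxy ester 23 and acrylate 24.

**22 to 21 (arm).** Enol ether 22 is the elimination product of dimethyl acetal 21. The two-carbon arm is carried as this acetal from step 2 onward, so no protecting-group steps are spent on C14 and C15.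

**21 to 17 (C3 and C17).** The C3 carbonyl and the carboxyl carbon on C8 are taken to CH2 and CH3 together, by Wolff–Kishner reduction of keto aldehyde 19. Aldehyde 19 comes from keto ester 17 through diol 18. Separate deoxygenations would need a neopentyl primary C–O cleavage. The forward step requires C10 to be the alkene already, since a C10 ketone would be reduced too.

**17 to 12 (C4–CH3, C10=CH2, C4–C10).** The two ketones of the ring-expanded dione are sterically similar, so they are told apart at birth. The retro-aldol cleavage of 12 gives the C3–C4 enolate, which is stored as silyl enol ether 14. This leaves only C10 as a ketone for methylenation (15), and the stored enolate is then methylated at C4 (17). Direct methylation followed by selective olefination would rest on a small steric difference.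

**12 to 11 (key cut, C9–C10 and C4–C5).** Both bonds are formed in one intramolecular photocycloaddition of enol ester 11. An intermolecular de Mayo reaction would have neither regiochemical nor facial control. Four stereocentres and two rings are traced back to the single centre C8 of 11; the forward reaction must give the straight adduct on the carboxyl face.

**11 to 1 + 2 + 9.** The enol ester is cut to acid 8 and dione 9. The quaternary centre of 8 is set by catalytic asymmetric allylation of keto ester 1 with allyl acetate 2, giving 3. The allyl group is cleaved to the acetal (5) before the ring alkene exists, and the ketone is removed via enol triflate 6 to give 7. This was preferred to deconjugative alkylation of a cyclopentenecarboxylate followed by resolution, which discards half the material and rests on an unknown enzyme selectivity.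

## Roads not taken

**Alternative 1:** The cyclopentane would come from contracting a cyclohexane made by a Diels–Alder reaction. A Lewis acid opens the C7–C8 epoxide of epoxy silyl ether A2 at tertiary C8, C9 migrates from the silyloxy carbon to C8, and aldehyde A1 results, with C14 as a formyl group on the new quaternary centre.
- Merits: thermal, scalable, and stereospecific at C8 (migration anti to the breaking C–O bond).
- Weak points: A1 carries an oxygen on C7 and a ketal on C10 that cost steps; enantiocontrol must come from the cycloaddition or the epoxidation; the bicycle must be grown from a neopentyl aldehyde, so C14 is set by addition next to C8 without a ring to guide it.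
- Comparison: in scalability and in avoiding a dilute photochemical step this road is better. The chosen plan sets against it that one centre controls four new ones in a single step, that no stray oxygen is left on C7, and that C14 and C15 are already present as the acetal arm.

**Alternative 2:** This road cuts C14–C15 and C12–C13 of the bicycle and takes the hydroazulene as made. Sensitised irradiation of 1,5-diene A4 (a β-alkoxyacrylate tied through oxygen and C16 to the C13=C14 alkene) gives the crossed adduct A3. Opening its donor–acceptor cyclobutane bond C15–C12, with capture of C15 by the ester carbonyl, would expand it to the lactone.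
- Merits: two C–C bonds and the tetrahydrofuran in one step, a strain-driven lactonisation, and C16 in the tether.
- Weak points: the synthesis of the carbocycle is left open; the face of C14 next to C8 is not fixed by the tether; the exocyclic methylene is a second alkene exposed to the sensitiser; the C12 oxygen and its configuration remain to be set.
- Comparison: for the bicycle alone this is shorter than steps 14–20 here, and that is a real advantage. The chosen plan sets against it a complete route to the carbocycle, a C14 centre formed inside a five-membered transition state under C16 control, and a photochemical step run where no competing alkene is present.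

**Alternative 3:** The C5–C9 bond is traced back to C5–C10 of a trans-decalin. Buffered solvolysis of equatorial mesylate A6 lets C5 shift from C10 to C9, contracting ring B and enlarging ring A; the C10 cation loses a methyl proton to give A5.
- Merits: one step sets the cis ring fusion and the exocyclic alkene, no late olefination is needed, and decalins of this type relate to chiral-pool terpenoids.
- Weak points: the cation can also lose a ring proton, shift hydride or methyl, or simply eliminate; A6 needs a quaternary C8 (methyl plus arm) beside the secondary mesylate, which is itself demanding.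
- Comparison: if the decalin came from the chiral pool this could be shorter than steps 1–13 and better in step economy. The chosen plan sets against it positional certainty: C10 is a ketone by construction and becomes the methylene by olefination, C4 receives its methyl through a regiodefined enolate, and nothing depends on how a cation partitions.

Key step: step 7

Remarks (assumptions):
- Atom labels C1–C20 are those used above; SMILES strings are authoritative for configuration.
- (R)-Methyl 2-hydroxybut-3-enoate (23) is taken as purchasable in enantiopure form; otherwise it is obtained from the commercial racemate by lipase resolution.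
- In step 1 the antipode of the ligand is chosen so that (R)-3 results; the sense of induction is to be confirmed on the first run.

## Route

Step 1
Reactants: 1 methyl 2-oxocyclopentane-1-carboxylate; 2 allyl acetate
Product: 3 methyl (1R)-2-oxo-1-(prop-2-en-1-yl)cyclopentane-1-carboxylate
Conditions: [Pd(C3H5)Cl]2 (cat.), DACH-phenyl Trost ligand (antipode giving (R)-3), 1,1,3,3-tetramethylguanidine, toluene, 0 °C
Reagents that add atoms: none
Why: Tsuji–Trost asymmetric allylic alkylation of a cyclic β-keto ester: the enolate attacks the π-allylpalladium complex inside the chiral pocket of the ligand, which selects the enolate face and sets quaternary C8, the only stereocentre carried into the key step.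

Step 2
Reactants: 3 methyl (1R)-2-oxo-1-(prop-2-en-1-yl)cyclopentane-1-carboxylate
Product: 5 methyl (1R)-1-(2,2-dimethoxyethyl)-2-oxocyclopentane-1-carboxylate, via keto aldehyde 4 (not isolated)
Conditions: O3, CH2Cl2/MeOH, −78 °C; Me2S; then CH(OMe)3, TsOH·H2O (cat.), rt
Reagents that add atoms: ozone, [O-][O+]=O (carbonyl oxygen of 4); trimethyl orthoformate, COC(OC)OC (both methoxy groups of 5)
Why: Ozonolysis cleaves the only alkene present (the ring alkene does not exist yet) and the aldehyde is acetalised in the same flask, the hindered α-quaternary ketone being slow to ketalise; the arm then travels as a base-stable acetal up to step 14.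

Step 3
Reactants: 5 methyl (1R)-1-(2,2-dimethoxyethyl)-2-oxocyclopentane-1-carboxylate
Product: 6 methyl (1R)-1-(2,2-dimethoxyethyl)-2-{[(trifluoromethyl)sulfonyl]oxy}cyclopent-2-ene-1-carboxylate
Conditions: KN(SiMe3)2, PhNTf2, THF, −78 °C
Reagents that add atoms: N-phenylbis(trifluoromethanesulfonimide), O=S(=O)(N(c1ccccc1)S(=O)(=O)C(F)(F)F)C(F)(F)F
Why: Enol triflate formation: C8 is quaternary, so the ketone can enolise only toward C5, and the potassium enolate is sulfonylated on oxygen.

Step 4
Reactants: 6 methyl (1R)-1-(2,2-dimethoxyethyl)-2-{[(trifluoromethyl)sulfonyl]oxy}cyclopent-2-ene-1-carboxylate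
Product: 7 methyl (1R)-1-(2,2-dimethoxyethyl)cyclopent-2-ene-1-carboxylate
Conditions: Pd(OAc)2 (cat.), PPh3, Et3N, HCO2H, DMF, 60 °C
Reagents that add atoms: none
Why: Palladium-catalysed formate reduction of a vinyl triflate (oxidative addition of zerovalent palladium, formate exchange, loss of CO2, reductive elimination) gives the C5=C9 alkene; the amine buffer protects the acetal.

Step 5
Reactants: 7 methyl (1R)-1-(2,2-dimethoxyethyl)cyclopent-2-ene-1-carboxylate
Product: 8 (1R)-1-(2,2-dimethoxyethyl)cyclopent-2-ene-1-carboxylic acid
Conditions: LiOH, THF/MeOH/H2O, 50 °C; then 1 M HCl to pH 4, 0 °C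
Reagents that add atoms: lithium hydroxide, [Li+].[OH-]
Why: Saponification of the hindered ester; the acetal is inert to base and should survive the brief cold acidification.

Step 6
Reactants: 8 (1R)-1-(2,2-dimethoxyethyl)cyclopent-2-ene-1-carboxylic acid; 9 2-methylcyclopentane-1,3-dione
Product: 11 2-methyl-3-oxocyclopent-1-en-1-yl (1R)-1-(2,2-dimethoxyethyl)cyclopent-2-ene-1-carboxylate, via acid chloride 10 (not isolated)
Conditions: 1-chloro-N,N,2-trimethylprop-1-en-1-amine, CH2Cl2, 0 °C; then 9, Et3N, 0 °C → rt
Reagents that add atoms: 1-chloro-N,N,2-trimethylprop-1-en-1-amine, CC(C)=C(Cl)N(C)C (chlorine of 10 only)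
Why: The neutral α-chloroenamine (Ghosez reagent) forms the acid chloride without free HCl, and the triethylammonium enolate of the 2-substituted dione is acylated on oxygen, since C-acylation would require a quaternary triketone.

Step 7
Reactants: 11 2-methyl-3-oxocyclopent-1-en-1-yl (1R)-1-(2,2-dimethoxyethyl)cyclopent-2-ene-1-carboxylate
Product: 12 lactone-bridged cyclobutane photoadduct (γ-lactone C8–C(=O)–O–C10–C9, cyclobutane C4–C5–C9–C10, cyclopentanone C10–C1–C2–C3(=O)–C4, cyclopentane C5–C9; 4-methyl, 8-(2,2-dimethoxyethyl); cis-anti-cis, 4S,5R,8R,9R,10S)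
Conditions: hν (350 nm, Pyrex), MeCN (0.01 M, degassed), rt
Reagents that add atoms: none
Why: Excitation of the 3-acyloxy-2-methylcyclopentenone and intersystem crossing give the enone triplet, which adds stepwise to the C5=C9 alkene; the closest known reaction type is the intramolecular de Mayo photocycloaddition of cyclic 1,3-dione enol esters tethered to cyclopentenes. The first bond, C10–C9, closes the γ-lactone by 1,5-closure (rule of five) through the three-atom tether O–C(=O)–C8; the second, C4–C5, closes the cyclobutane by collapse of the 1,4-biradical. C9 and C10 are set by the tether, because the acyloxy carbon can reach C9 only on the face of C8 that carries the carboxyl group, so the new C9–C10 bond is cis to the future C17. C5 follows because a cyclobutane can only be cis-fused to the cyclopentane, and C4 because the cyclopentanone must be cis-fused to the cyclobutane, where it lies anti to the cyclopentane. The step needs the straight and not the crossed adduct and a single face; the short tether enforces both, so the one stereocentre of 11 controls four new ones. The saturated acetal arm offers no second alkene, and long-wavelength irradiation at high dilution is chosen to disfavour acyl migration of the enol ester.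

Step 8
Reactants: 12 lactone-bridged cyclobutane photoadduct
Product: 14 methyl (1R,3aR,8aR)-1-(2,2-dimethoxyethyl)-4-methyl-8-oxo-5-[(trimethylsilyl)oxy]-1,2,3,3a,6,7,8,8a-octahydroazulene-1-carboxylate, via sodium enolate 13 (not isolated)
Conditions: NaOMe (1.05 equiv), 15-crown-5, THF, −20 → 0 °C; then Me3SiCl, Et3N, −78 → 0 °C
Reagents that add atoms: sodium methoxide, [Na+].[O-]C; chlorotrimethylsilane, C[Si](C)(C)Cl
Why: Methoxide opens the strained lactone at the acyl carbon and the released C10 alkoxide undergoes retro-aldol cleavage of the C4–C10 bond (de Mayo fragmentation), giving the C10 ketone and, regiospecifically, the C3–C4 enolate 13, which is silylated on oxygen; the silyl enol ether masks C3 and stores the site of the later methylation, and the hindered C9–H is not expected to exchange at low temperature.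

Step 9
Reactants: 14 methyl (1R,3aR,8aR)-1-(2,2-dimethoxyethyl)-4-methyl-8-oxo-5-[(trimethylsilyl)oxy]-1,2,3,3a,6,7,8,8a-octahydroazulene-1-carboxylate
Product: 15 methyl (1R,3aR,8aS)-1-(2,2-dimethoxyethyl)-4-methyl-8-methylidene-5-[(trimethylsilyl)oxy]-1,2,3,3a,6,7,8,8a-octahydroazulene-1-carboxylate
Conditions: Cp2TiMe2, toluene, 70 °C, dark
Reagents that add atoms: dimethyltitanocene, [CH3-].[CH3-].[Ti+4].[cH-]1cccc1.[cH-]1cccc1
Why: Petasis methylenation (Cp2Ti=CH2, formed by loss of methane, adds to the ketone and extrudes titanocene oxide) is non-basic, so C9 cannot epimerise; the quaternary ester reacts far more slowly than the ketone and the silyl enol ether is inert.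

Step 10
Reactants: 15 methyl (1R,3aR,8aS)-1-(2,2-dimethoxyethyl)-4-methyl-8-methylidene-5-[(trimethylsilyl)oxy]-1,2,3,3a,6,7,8,8a-octahydroazulene-1-carboxylate
Product: 17 methyl (1R,3aR,8aS)-1-(2,2-dimethoxyethyl)-4,4-dimethyl-8-methylidene-5-oxodecahydroazulene-1-carboxylate, via ammonium enolate 16 (not isolated)
Conditions: BnMe3NF, MeI, 4 Å MS, THF, 0 °C → rt
Reagents that add atoms: iodomethane, CI
Why: Fluoride cleaves the Si–O bond and releases the tetrasubstituted enolate only at C3–C4 (regiospecific alkylation of a silyl enol ether, Kuwajima–Nakamura type); C-methylation completes the gem-dimethyl group and removes the C4 stereocentre, and fluoride is used because methyllithium would attack the ester.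

Step 11
Reactants: 17 methyl (1R,3aR,8aS)-1-(2,2-dimethoxyethyl)-4,4-dimethyl-8-methylidene-5-oxodecahydroazulene-1-carboxylate
Product: 18 (1R,3aR,8aS)-1-(2,2-dimethoxyethyl)-1-(hydroxymethyl)-4,4-dimethyl-8-methylidenedecahydroazulen-5-ol (carbinol epimers at C3)
Conditions: LiAlH4, THF, 0 °C → rt
Reagents that add atoms: none
Why: Hydride reduction takes the neopentyl ester to the primary alcohol and the C3 ketone to the carbinol; the epimer mixture is of no consequence, and acetal and alkene are inert.

Step 12
Reactants: 18 (1R,3aR,8aS)-1-(2,2-dimethoxyethyl)-1-(hydroxymethyl)-4,4-dimethyl-8-methylidenedecahydroazulen-5-ol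
Product: 19 (1R,3aR,8aS)-1-(2,2-dimethoxyethyl)-4,4-dimethyl-8-methylidene-5-oxodecahydroazulene-1-carbaldehyde
Conditions: Dess–Martin periodinane, NaHCO3, CH2Cl2, rt
Reagents that add atoms: none
Why: Dess–Martin oxidation brings both hydroxyl groups to the carbonyl level under buffered conditions that spare the acetal; the aldehyde has no α-hydrogen and cannot enolise.

Step 13
Reactants: 19 (1R,3aR,8aS)-1-(2,2-dimethoxyethyl)-4,4-dimethyl-8-methylidene-5-oxodecahydroazulene-1-carbaldehyde
Product: 21 (1S,3aR,8aS)-1-(2,2-dimethoxyethyl)-1,4,4-trimethyl-8-methylidenedecahydroazulene, via bis-hydrazone 20 (not isolated)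
Conditions: N2H4·H2O, diethylene glycol, 130 °C; then KOH, 200 °C, Ar
Reagents that add atoms: hydrazine hydrate, NN.O (nitrogen atoms of 20 only)
Why: Wolff–Kishner reduction (Huang–Minlon procedure): both hydrazones lose nitrogen under hydroxide at high temperature, turning C3=O into CH2 and the formyl group into the C17 methyl in one operation; acetal and isolated alkene are stable to base, and oxygen is excluded so that no diimide can form.

Step 14
Reactants: 21 (1S,3aR,8aS)-1-(2,2-dimethoxyethyl)-1,4,4-trimethyl-8-methylidenedecahydroazulene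
Product: 22 (1R,3aR,8aS)-1-(2-methoxyethenyl)-1,4,4-trimethyl-8-methylidenedecahydroazulene (E/Z mixture)
Conditions: Me3SiOTf, iPr2NEt, CH2Cl2, −20 °C → rt
Reagents that add atoms: none
Why: Gassman-type conversion of an acetal into an enol ether: the silyl triflate ionises the acetal and the hindered amine removes a C14 proton; the E/Z ratio is irrelevant because C14 becomes a radical centre, and the buffered medium spares the exocyclic alkene.

Step 15
Reactants: 23 methyl (2R)-2-hydroxybut-3-enoate; 24 tert-butyl acrylate
Product: 25 1-tert-butyl 5-methyl (2E,4R)-4-hydroxypent-2-enedioate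
Conditions: second-generation Hoveyda–Grubbs catalyst, RuCl2(H2IMes)(=CH-C6H4-2-OiPr) (cat.), 24 in excess, CH2Cl2, 40 °C
Reagents that add atoms: none
Why: Olefin cross-metathesis of an allylic alcohol with an acrylate should give the E-enoate; the carbinol centre (future C16) is not involved.

Step 16
Reactants: 22 (1R,3aR,8aS)-1-(2-methoxyethenyl)-1,4,4-trimethyl-8-methylidenedecahydroazulene; 25 1-tert-butyl 5-methyl (2E,4R)-4-hydroxypent-2-enedioate
Product: 26 1-tert-butyl 5-methyl (2E,4R)-4-{2-bromo-1-methoxy-2-[(1R,3aR,8aS)-1,4,4-trimethyl-8-methylidenedecahydroazulen-1-yl]ethoxy}pent-2-enedioate (mixture at C14 and C15)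
Conditions: NBS, 25 (1.5 equiv), CH2Cl2, −40 → 0 °C
Reagents that add atoms: N-bromosuccinimide, O=C1CCC(=O)N1Br
Why: Bromoetherification (haloacetal formation): the bromonium source attacks the electron-rich enol ether at C14 far faster than the 1,1-disubstituted alkene, and alcohol 25 captures the oxocarbenium ion at C15; the configurations at C14 and C15 do not matter.

Step 17
Reactants: 26 1-tert-butyl 5-methyl (2E,4R)-4-{2-bromo-1-methoxy-2-[(1R,3aR,8aS)-1,4,4-trimethyl-8-methylidenedecahydroazulen-1-yl]ethoxy}pent-2-enedioate
Product: 27 methyl (2R,3R,4R)-3-(2-tert-butoxy-2-oxoethyl)-5-methoxy-4-[(1R,3aR,8aS)-1,4,4-trimethyl-8-methylidenedecahydroazulen-1-yl]oxolane-2-carboxylate (anomers at C15)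
Conditions: Bu3SnH, AIBN, PhH, 80 °C, slow addition
Reagents that add atoms: none
Why: Ueno–Stork radical cyclisation: the C14 radical closes 5-exo-trig onto C13 of the enoate through a chair-like transition state (Beckwith–Houk model) in which the C16 ester is pseudo-equatorial, so C13–C12 forms trans to it, and the substituent on the radical carbon is pseudo-equatorial, so C14–C8 forms cis to C13–C12; C16 thereby sets C13 and C14, and the α-ester radical is reduced by the stannane.

Step 18
Reactants: 27 methyl (2R,3R,4R)-3-(2-tert-butoxy-2-oxoethyl)-5-methoxy-4-[(1R,3aR,8aS)-1,4,4-trimethyl-8-methylidenedecahydroazulen-1-yl]oxolane-2-carboxylate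
Product: 29 methyl (1S,5R,6R,8R)-3-oxo-8-[(1R,3aR,8aS)-1,4,4-trimethyl-8-methylidenedecahydroazulen-1-yl]-2,7-dioxabicyclo[3.2.1]octane-6-carboxylate, via trimethylsilyl ester 28 (not isolated)
Conditions: Me3SiOTf, 2,6-lutidine, CH2Cl2, 0 °C → rt; aq. NaHCO3
Reagents that add atoms: trimethylsilyl trifluoromethanesulfonate, C[Si](C)(C)OS(=O)(=O)C(F)(F)F (silicon of 28 only)
Why: The silyl triflate converts the tert-butyl ester into silyl ester 28 with loss of 2-methylpropene and ionises the methyl acetal at C15 as its lutidinium adduct; the ester oxygen, held on the same face by C13, captures C15 to give the acyloxy acetal (lactonisation by acetal exchange), so C15 is fixed by bridging, and the buffered aprotic medium is chosen to spare the exocyclic alkene.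

Step 19
Reactants: 29 methyl (1S,5R,6R,8R)-3-oxo-8-[(1R,3aR,8aS)-1,4,4-trimethyl-8-methylidenedecahydroazulen-1-yl]-2,7-dioxabicyclo[3.2.1]octane-6-carboxylate
Product: 31 methyl (1S,4S,5S,6R,8R)-4-hydroxy-3-oxo-8-[(1R,3aR,8aS)-1,4,4-trimethyl-8-methylidenedecahydroazulen-1-yl]-2,7-dioxabicyclo[3.2.1]octane-6-carboxylate, via lithium enolate 30 (not isolated)
Conditions: LiN(SiMe3)2, THF, −78 °C; then 2-(phenylsulfonyl)-3-phenyloxaziridine, −78 °C; aq. NH4Cl
Reagents that add atoms: 2-(phenylsulfonyl)-3-phenyloxaziridine, O=S(=O)(N1OC1c1ccccc1)c1ccccc1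
Why: Davis enolate oxidation: the δ-lactone CH2 (C12) is more acidic and more accessible than the tertiary, endo-oriented C16–H of the methyl ester, and the oxidant should approach C12 anti to the hydroazulene, which sits on C14 over the lactone ring, giving the equatorial 12S alcohol.

Step 20
Reactants: 31 methyl (1S,4S,5S,6R,8R)-4-hydroxy-3-oxo-8-[(1R,3aR,8aS)-1,4,4-trimethyl-8-methylidenedecahydroazulen-1-yl]-2,7-dioxabicyclo[3.2.1]octane-6-carboxylate
Product: 32 methyl (1S,4S,5R,6R,8R)-4-acetoxy-3-oxo-8-[(1R,3aR,8aS)-1,4,4-trimethyl-8-methylidenedecahydroazulen-1-yl]-2,7-dioxabicyclo[3.2.1]octane-6-carboxylate (CNP0215240.1)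
Conditions: Ac2O, pyridine, DMAP (cat.), CH2Cl2, 0 °C
Reagents that add atoms: acetic anhydride, CC(=O)OC(C)=O
Why: DMAP-catalysed O-acetylation under mild, weakly basic conditions that should not epimerise C12 or C16.

## Compound list

1 | methyl 2-oxocyclopentane-1-carboxylate | COC(=O)C1CCCC1=O | starting material
2 | allyl acetate | CC(=O)OCC=C | starting material
3 | methyl (1R)-2-oxo-1-(prop-2-en-1-yl)cyclopentane-1-carboxylate | COC(=O)[C@@]1(CC=C)CCCC1=O | intermediate
4 | methyl (1R)-2-oxo-1-(2-oxoethyl)cyclopentane-1-carboxylate | COC(=O)[C@@]1(CC=O)CCCC1=O | intermediate (not isolated)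
5 | methyl (1R)-1-(2,2-dimethoxyethyl)-2-oxocyclopentane-1-carboxylate | COC(=O)[C@@]1(CC(OC)OC)CCCC1=O | intermediate
6 | methyl (1R)-1-(2,2-dimethoxyethyl)-2-{[(trifluoromethyl)sulfonyl]oxy}cyclopent-2-ene-1-carboxylate | COC(=O)[C@@]1(CC(OC)OC)CCC=C1OS(=O)(=O)C(F)(F)F | intermediate
7 | methyl (1R)-1-(2,2-dimethoxyethyl)cyclopent-2-ene-1-carboxylate | COC(=O)[C@@]1(CC(OC)OC)CCC=C1 | intermediate
8 | (1R)-1-(2,2-dimethoxyethyl)cyclopent-2-ene-1-carboxylic acid | OC(=O)[C@@]1(CC(OC)OC)CCC=C1 | intermediate
9 | 2-methylcyclopentane-1,3-dione | CC1C(=O)CCC1=O | starting material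
10 | (1R)-1-(2,2-dimethoxyethyl)cyclopent-2-ene-1-carbonyl chloride | ClC(=O)[C@@]1(CC(OC)OC)CCC=C1 | intermediate (not isolated)
11 | 2-methyl-3-oxocyclopent-1-en-1-yl (1R)-1-(2,2-dimethoxyethyl)cyclopent-2-ene-1-carboxylate | CC1=C(OC(=O)[C@@]2(CC(OC)OC)CCC=C2)CCC1=O | intermediate
12 | lactone-bridged cyclobutane photoadduct, cis-anti-cis (4S,5R,8R,9R,10S) | O=C1O[C@]23CCC(=O)[C@@]2(C)[C@@H]4CC[C@@]1(CC(OC)OC)[C@H]34 | intermediate
13 | sodium C3–C4 enolate of the ring-expanded diketo ester | O=C1CCC([O-])=C(C)[C@@H]2CC[C@@](C(=O)OC)(CC(OC)OC)[C@H]12.[Na+] | intermediate (not isolated)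
14 | methyl (1R,3aR,8aR)-1-(2,2-dimethoxyethyl)-4-methyl-8-oxo-5-[(trimethylsilyl)oxy]-1,2,3,3a,6,7,8,8a-octahydroazulene-1-carboxylate | O=C1CCC(O[Si](C)(C)C)=C(C)[C@@H]2CC[C@@](C(=O)OC)(CC(OC)OC)[C@H]12 | intermediate
15 | methyl (1R,3aR,8aS)-1-(2,2-dimethoxyethyl)-4-methyl-8-methylidene-5-[(trimethylsilyl)oxy]-1,2,3,3a,6,7,8,8a-octahydroazulene-1-carboxylate | C=C1CCC(O[Si](C)(C)C)=C(C)[C@@H]2CC[C@@](C(=O)OC)(CC(OC)OC)[C@H]12 | intermediate
16 | benzyltrimethylammonium C3–C4 enolate of 17 | C=C1CCC([O-])=C(C)[C@@H]2CC[C@@](C(=O)OC)(CC(OC)OC)[C@H]12.C[N+](C)(C)Cc1ccccc1 | intermediate (not isolated)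
17 | methyl (1R,3aR,8aS)-1-(2,2-dimethoxyethyl)-4,4-dimethyl-8-methylidene-5-oxodecahydroazulene-1-carboxylate | C=C1CCC(=O)C(C)(C)[C@@H]2CC[C@@](C(=O)OC)(CC(OC)OC)[C@H]12 | intermediate
18 | (1R,3aR,8aS)-1-(2,2-dimethoxyethyl)-1-(hydroxymethyl)-4,4-dimethyl-8-methylidenedecahydroazulen-5-ol (carbinol epimers) | C=C1CCC(O)C(C)(C)[C@@H]2CC[C@@](CO)(CC(OC)OC)[C@H]12 | intermediate
19 | (1R,3aR,8aS)-1-(2,2-dimethoxyethyl)-4,4-dimethyl-8-methylidene-5-oxodecahydroazulene-1-carbaldehyde | C=C1CCC(=O)C(C)(C)[C@@H]2CC[C@@](C=O)(CC(OC)OC)[C@H]12 | intermediate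
20 | bis-hydrazone of 19 | C=C1CCC(=NN)C(C)(C)[C@@H]2CC[C@@](C=NN)(CC(OC)OC)[C@H]12 | intermediate (not isolated)
21 | (1S,3aR,8aS)-1-(2,2-dimethoxyethyl)-1,4,4-trimethyl-8-methylidenedecahydroazulene | C=C1CCCC(C)(C)[C@@H]2CC[C@@](C)(CC(OC)OC)[C@H]12 | intermediate
22 | (1R,3aR,8aS)-1-(2-methoxyethenyl)-1,4,4-trimethyl-8-methylidenedecahydroazulene (E/Z mixture) | C=C1CCCC(C)(C)[C@@H]2CC[C@@](C)(C=COC)[C@H]12 | intermediate
23 | methyl (2R)-2-hydroxybut-3-enoate | COC(=O)[C@H](O)C=C | starting material
24 | tert-butyl acrylate | C=CC(=O)OC(C)(C)C | starting material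
25 | 1-tert-butyl 5-methyl (2E,4R)-4-hydroxypent-2-enedioate | COC(=O)[C@H](O)/C=C/C(=O)OC(C)(C)C | intermediate
26 | 1-tert-butyl 5-methyl (2E,4R)-4-{2-bromo-1-methoxy-2-[(1R,3aR,8aS)-1,4,4-trimethyl-8-methylidenedecahydroazulen-1-yl]ethoxy}pent-2-enedioate (mixture at C14, C15) | C=C1CCCC(C)(C)[C@@H]2CC[C@@](C)(C(Br)C(OC)O[C@@H](C(=O)OC)/C=C/C(=O)OC(C)(C)C)[C@H]12 | intermediate
27 | methyl (2R,3R,4R)-3-(2-tert-butoxy-2-oxoethyl)-5-methoxy-4-[(1R,3aR,8aS)-1,4,4-trimethyl-8-methylidenedecahydroazulen-1-yl]oxolane-2-carboxylate (anomers) | C=C1CCCC(C)(C)[C@@H]2CC[C@@](C)([C@@H]3C(OC)O[C@@H](C(=O)OC)[C@@H]3CC(=O)OC(C)(C)C)[C@H]12 | intermediate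
28 | trimethylsilyl ester corresponding to 27 | C=C1CCCC(C)(C)[C@@H]2CC[C@@](C)([C@@H]3C(OC)O[C@@H](C(=O)OC)[C@@H]3CC(=O)O[Si](C)(C)C)[C@H]12 | intermediate (not isolated)
29 | methyl (1S,5R,6R,8R)-3-oxo-8-[(1R,3aR,8aS)-1,4,4-trimethyl-8-methylidenedecahydroazulen-1-yl]-2,7-dioxabicyclo[3.2.1]octane-6-carboxylate | C=C1CCCC(C)(C)[C@@H]2CC[C@@](C)([C@@H]3[C@@H]4OC(=O)C[C@H]3[C@H](C(=O)OC)O4)[C@H]12 | intermediate
30 | lithium enolate of 29 | C=C1CCCC(C)(C)[C@@H]2CC[C@@](C)([C@@H]3[C@@H]4OC([O-])=C[C@H]3[C@H](C(=O)OC)O4)[C@H]12.[Li+] | intermediate (not isolated)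
31 | methyl (1S,4S,5S,6R,8R)-4-hydroxy-3-oxo-8-[(1R,3aR,8aS)-1,4,4-trimethyl-8-methylidenedecahydroazulen-1-yl]-2,7-dioxabicyclo[3.2.1]octane-6-carboxylate | C=C1CCCC(C)(C)[C@@H]2CC[C@@](C)([C@@H]3[C@@H]4OC(=O)[C@@H](O)[C@H]3[C@H](C(=O)OC)O4)[C@H]12 | intermediate
32 | methyl (1S,4S,5R,6R,8R)-4-acetoxy-3-oxo-8-[(1R,3aR,8aS)-1,4,4-trimethyl-8-methylidenedecahydroazulen-1-yl]-2,7-dioxabicyclo[3.2.1]octane-6-carboxylate | C=C1CCCC(C)(C)[C@@H]2CC[C@@](C)([C@@H]3[C@@H]4OC(=O)[C@@H](OC(C)=O)[C@H]3[C@H](C(=O)OC)O4)[C@H]12 | target

## Step count and least certain steps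

Total: 20 steps. Longest linear sequence: 19 steps (steps 1–14 and 16–20, from 1 to 32); step 15 is a one-step branch.

**Step 7 (key step).** The most likely failure is acyl migration of the excited enol ester (a photo-Fries-type 1,3-shift) or unproductive decay, because the chromophore is a vinylogous anhydride; crossed addition is unlikely with a three-atom tether. Fallback, from 7 back to 12: ester 7 is reduced with LiAlH4 to [(1R)-1-(2,2-dimethoxyethyl)cyclopent-2-en-1-yl]methanol F1. Its sodium alkoxide displaces chloride from 3-chloro-2-methylcyclopent-2-en-1-one to give the vinylogous ester 3-{[(1R)-1-(2,2-dimethoxyethyl)cyclopent-2-en-1-yl]methoxy}-2-methylcyclopent-2-en-1-one F2, an alkoxyenone that cannot undergo acyl migration. Irradiation forms the same two C–C bonds and gives the ether photoadduct F3. Oxidation of its O–CH2 group with RuCl3 (cat.)/NaIO4 gives lactone 12.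

**Step 8.** The most likely failure is hydrolytic loss of the trimethylsilyl enol ether during isolation or during step 9, which would erase the stored regiochemistry; slow opening of the hindered lactone by suspended methoxide would have a similar effect through enolate equilibration. Fallback, from 12 back to 17: enolate 13 is quenched in the same flask with iodomethane to give methyl (1R,3aR,8aR)-1-(2,2-dimethoxyethyl)-4,4-dimethyl-5,8-dioxodecahydroazulene-1-carboxylate F4. The C10 ketone of F4 is then methylenated with Cp2TiMe2, relying on the neopentyl hindrance of C3 beside the new quaternary C4, to give 17.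

**Step 13.** The most likely failure is incomplete reduction at the hindered C3 hydrazone (azine formation), or migration or partial reduction of the exocyclic alkene in hot alkaline hydrazine. Fallback, from 18 back to 21: diol 18 is converted (NaH, CS2, MeI) into the bis(S-methyl dithiocarbonate) of 18 F5, and both C–O bonds are cleaved by Barton–McCombie reduction (Bu3SnH, AIBN, hot xylene) to give 21.

**Step 17.** The most likely failure is erosion of the cis relation between C14 and C13, because the radical carbon bears a tertiary alkyl group, together with premature reduction of the hindered radical. Fallback, from crude 27 (mixed at C14) back to 29: Me3SiOTf/iPr2NEt eliminates methanol to give methyl (2R,3R)-3-(2-tert-butoxy-2-oxoethyl)-4-[(1R,3aR,8aS)-1,4,4-trimethyl-8-methylidenedecahydroazulen-1-yl]-2,3-dihydrofuran-2-carboxylate F6, in which C14 is trigonal. A catalytic sulfonic acid then protonates the enol ether (much faster than the 1,1-dialkyl alkene) at C14 anti to the C13 side chain, and the tert-butyl ester captures C15 with loss of 2-methylpropene to give 29.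

**Step 18.** The most likely failure is diversion of the C15 cation, either by elimination to the dihydrofuran or by capture by the exocyclic alkene through a six-membered ring. Fallback, from 27 back to 29: aqueous H3PO4 in toluene hydrolyses both the acetal and the tert-butyl ester, water intercepting the cation, to give 2-[(2R,3R,4R)-5-hydroxy-2-(methoxycarbonyl)-4-[(1R,3aR,8aS)-1,4,4-trimethyl-8-methylidenedecahydroazulen-1-yl]oxolan-3-yl]acetic acid F7. The ring is then closed by acylation of the lactol hydroxyl (2,4,6-trichlorobenzoyl chloride, Et3N, DMAP) to give 29.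

**Step 19.** The most likely failure is loss of facial selectivity at C12, since the endo face is flanked by the O–C16 bridge, or competing deprotonation at C16. Fallback, from 29 to 32: if the epimeric alcohol methyl (1S,4R,5S,6R,8R)-4-hydroxy-3-oxo-8-[(1R,3aR,8aS)-1,4,4-trimethyl-8-methylidenedecahydroazulen-1-yl]-2,7-dioxabicyclo[3.2.1]octane-6-carboxylate F8 predominates, it is converted directly into 32 by Mitsunobu reaction with acetic acid (PPh3, diisopropyl azodicarboxylate), which inverts C12.

## Further compounds

F1 | step 7 | [(1R)-1-(2,2-dimethoxyethyl)cyclopent-2-en-1-yl]methanol | OC[C@@]1(CC(OC)OC)CCC=C1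
F2 | step 7 | 3-{[(1R)-1-(2,2-dimethoxyethyl)cyclopent-2-en-1-yl]methoxy}-2-methylcyclopent-2-en-1-one | CC1=C(OC[C@@]2(CC(OC)OC)CCC=C2)CCC1=O
F3 | step 7 | ether photoadduct (12 with CH2 in place of the lactone carbonyl) | C1O[C@]23CCC(=O)[C@@]2(C)[C@@H]4CC[C@@]1(CC(OC)OC)[C@H]34
F4 | step 8 | methyl (1R,3aR,8aR)-1-(2,2-dimethoxyethyl)-4,4-dimethyl-5,8-dioxodecahydroazulene-1-carboxylate | O=C1CCC(=O)C(C)(C)[C@@H]2CC[C@@](C(=O)OC)(CC(OC)OC)[C@H]12
F5 | step 13 | bis(S-methyl dithiocarbonate) of 18 | C=C1CCC(OC(=S)SC)C(C)(C)[C@@H]2CC[C@@](COC(=S)SC)(CC(OC)OC)[C@H]12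
F6 | step 17 | methyl (2R,3R)-3-(2-tert-butoxy-2-oxoethyl)-4-[(1R,3aR,8aS)-1,4,4-trimethyl-8-methylidenedecahydroazulen-1-yl]-2,3-dihydrofuran-2-carboxylate | C=C1CCCC(C)(C)[C@@H]2CC[C@@](C)(C3=CO[C@@H](C(=O)OC)[C@@H]3CC(=O)OC(C)(C)C)[C@H]12
F7 | step 18 | 2-[(2R,3R,4R)-5-hydroxy-2-(methoxycarbonyl)-4-[(1R,3aR,8aS)-1,4,4-trimethyl-8-methylidenedecahydroazulen-1-yl]oxolan-3-yl]acetic acid | C=C1CCCC(C)(C)[C@@H]2CC[C@@](C)([C@@H]3C(O)O[C@@H](C(=O)OC)[C@@H]3CC(=O)O)[C@H]12
F8 | step 19 | methyl (1S,4R,5S,6R,8R)-4-hydroxy-3-oxo-8-[(1R,3aR,8aS)-1,4,4-trimethyl-8-methylidenedecahydroazulen-1-yl]-2,7-dioxabicyclo[3.2.1]octane-6-carboxylate | C=C1CCCC(C)(C)[C@@H]2CC[C@@](C)([C@@H]3[C@@H]4OC(=O)[C@H](O)[C@H]3[C@H](C(=O)OC)O4)[C@H]12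
A1 | alternative 1 | hydroazulene C14 aldehyde with C7 triethylsilyloxy group and C10 dioxolane | O=C[C@]1(C)[C@H](O[Si](CC)(CC)CC)C[C@H]2C(C)(C)CCCC3(OCCO3)[C@@H]12
A2 | alternative 1 | C7–C8 epoxide with C14 triethylsilyloxy group on the six-membered ring (semipinacol substrate; C14 configuration left open) | C[C@@]12O[C@@H]1C[C@H]3C(C)(C)CCCC4(OCCO4)[C@H]3C2O[Si](CC)(CC)CC
A3 | alternative 2 | 2-oxabicyclo[2.1.1]hexane diester on the hydroazulene (C12 unassigned) | C=C1CCCC(C)(C)[C@@H]2CC[C@@](C)([C@@H]3[C@H]4O[C@@H](C(=O)OC)[C@@H]3C4C(=O)OC(C)(C)C)[C@H]12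
A4 | alternative 2 | 1,5-diene: β-alkoxyacrylate tethered through oxygen and C16 to the C13=C14 alkene | C=C1CCCC(C)(C)[C@@H]2CC[C@@](C)(/C=C/[C@@H](O/C=C/C(=O)OC(C)(C)C)C(=O)OC)[C@H]12
A5 | alternative 3 | cis-hydroazulene with exocyclic methylene and 2-pivaloyloxyethyl arm on C8 | C=C1CCCC(C)(C)[C@@H]2CC[C@@](C)(CCOC(=O)C(C)(C)C)[C@H]12
A6 | alternative 3 | trans-decalin with equatorial C9 mesylate, C8 methyl and 2-pivaloyloxyethyl arm | CC1(C)CCC[C@]2(C)[C@@H](OS(C)(=O)=O)[C@](C)(CCOC(=O)C(C)(C)C)CC[C@@H]12
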